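**Retrosynthetic overview**
- The target is reached by acid hydrolysis of a dioxolane, which unveils the enone; the cis C4 carbinol comes from a CBS reduction of the neighbouring ketone, with C5 already set.
- The C5–side-chain bond is made by Enders SAMP-hydrazone alkylation of 7-methyl-1,4-dioxaspiro[4.5]dec-6-en-8-one with all-E geranylgeranyl bromide; this joins the two fragments and sets C5.
- The only ring of the target, the cyclohexenone, is closed by intramolecular aldol condensation of 2-(3-oxopentyl)-1,3-dioxolane-2-carbaldehyde. That keto-aldehyde comes from ozonolytic opening of the ketal of 3-ethylcyclopent-2-enone, made from cyclopentane-1,3-dione.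
- Geranylgeranyl bromide comes from (2E,6E)-farnesol by Weiler homologation (acetoacetate dianion, Z enol phosphate, Me2CuLi), then DIBAL-H and PBr3.
- Ring order: one ring, formed in step 11 before the fragment union in step 13.

Assumption: metalated or boron-bound forms of a numbered compound (enolates, azaenolates, alkoxides, borate esters) are counted with that compound; neutral covalent intermediates that are not isolated carry their own number.

**Side-chain fragment**

Step 1
Reactants: 1 (2E,6E)-farnesol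
Product: 2 (2E,6E)-farnesyl bromide
Conditions: PBr3, Et2O, −10 °C → 0 °C
Reagents that add atoms: phosphorus tribromide, BrP(Br)Br
Why: Bromination with PBr3 is an SN2 substitution on the primary allylic bromophosphite, and at low temperature it leaves the 2E geometry untouched.

Step 2
Reactants: 2 (2E,6E)-farnesyl bromide; 3 ethyl acetoacetate
Product: 4 ethyl (6E,10E)-7,11,15-trimethyl-3-oxohexadeca-6,10,14-trienoate
Conditions: NaH, THF, 0 °C; n-BuLi, 0 °C; then 2, 0 °C → rt; aq. HCl
Reagents that add atoms: none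
Why: Weiler dianion alkylation: the more basic terminal carbanion of the acetoacetate dianion is alkylated by the allylic bromide in an SN2 reaction.

Step 3
Reactants: 4 ethyl (6E,10E)-7,11,15-trimethyl-3-oxohexadeca-6,10,14-trienoate
Product: 5 ethyl (2Z,6E,10E)-3-[(diethoxyphosphoryl)oxy]-7,11,15-trimethylhexadeca-2,6,10,14-tetraenoate
Conditions: NaH, Et2O, 0 °C; ClP(O)(OEt)2, 0 °C → rt
Reagents that add atoms: diethyl chlorophosphate, CCOP(=O)(Cl)OCC
Why: O-Phosphorylation of the sodium-chelated enolate gives the Z enol phosphate, because the chelate holds the enolate oxygen cis to the ester.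

Step 4
Reactants: 5 ethyl (2Z,6E,10E)-3-[(diethoxyphosphoryl)oxy]-7,11,15-trimethylhexadeca-2,6,10,14-tetraenoate
Product: 6 ethyl (2E,6E,10E)-3,7,11,15-tetramethylhexadeca-2,6,10,14-tetraenoate
Conditions: Me2CuLi (from MeLi, CuI), Et2O, −78 °C → −45 °C; aq. NH4Cl
Reagents that add atoms: lithium dimethylcuprate, [Li+].C[Cu-]C
Why: Cuprate addition–elimination (Weiler enol phosphate coupling) replaces the phosphate by methyl with retention, so the Z enol phosphate gives the 2E trisubstituted alkene.

Step 5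
Reactants: 6 ethyl (2E,6E,10E)-3,7,11,15-tetramethylhexadeca-2,6,10,14-tetraenoate
Product: 7 (2E,6E,10E)-geranylgeraniol
Conditions: iBu2AlH (2.5 equiv), toluene, −78 °C; aq. NaOH work-up
Reagents that add atoms: none
Why: DIBAL-H 1,2-reduction of the unsaturated ester gives the allylic alcohol without conjugate reduction or alkene isomerisation.

Step 6
Reactants: 7 (2E,6E,10E)-geranylgeraniol
Product: 8 (2E,6E,10E)-geranylgeranyl bromide
Conditions: PBr3, Et2O, −10 °C → 0 °C
Reagents that add atoms: phosphorus tribromide, BrP(Br)Br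
Why: Bromination with PBr3 (SN2 on the primary allylic bromophosphite) keeps all three E alkenes and gives the electrophile for the fragment union.

**Ring fragment**

Step 7
Reactants: 9 cyclopentane-1,3-dione
Product: 10 3-ethoxycyclopent-2-en-1-one
Conditions: EtOH, TsOH·H2O (cat.), toluene, reflux, Dean–Stark
Reagents that add atoms: ethanol, CCO
Why: Acid-catalysed enol etherification of the enolised 1,3-dione under azeotropic water removal gives the vinylogous ester.

Step 8
Reactants: 10 3-ethoxycyclopent-2-en-1-one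
Product: 12 3-ethylcyclopent-2-en-1-one, via 3-ethoxy-1-ethylcyclopent-2-en-1-ol 11 (not isolated)
Conditions: EtMgBr, THF, 0 °C; then 1 M aq. HCl, rt
Reagents that add atoms: ethylmagnesium bromide, CC[Mg]Br; water, O
Why: Stork–Danheiser alkylative transposition: 1,2-addition of the Grignard reagent, then acid hydrolysis of the enol ether and loss of water, gives the 3-alkyl enone.

Step 9
Reactants: 12 3-ethylcyclopent-2-en-1-one
Product: 13 7-ethyl-1,4-dioxaspiro[4.4]non-6-ene
Conditions: (Me3SiOCH2)2, Me3SiOTf (cat.), CH2Cl2, −78 °C → −20 °C; pyridine quench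
Reagents that add atoms: 1,2-bis(trimethylsilyloxy)ethane, C[Si](C)(C)OCCO[Si](C)(C)C
Why: Noyori ketalisation is driven by formation of (Me3Si)2O and, being aprotic and kinetic, leaves the double bond in the 6,7-position.

Step 10
Reactants: 13 7-ethyl-1,4-dioxaspiro[4.4]non-6-ene
Product: 15 2-(3-oxopentyl)-1,3-dioxolane-2-carbaldehyde, via secondary ozonide 14 (not isolated)
Conditions: O3, CH2Cl2, −78 °C; then Me2S, −78 °C → rt
Reagents that add atoms: ozone, [O-][O+]=O
Why: Ozonolysis (Criegee mechanism) of the only alkene with reductive work-up opens the five-membered ring to an ethyl ketone and a non-enolisable ketal aldehyde.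

Step 11
Reactants: 15 2-(3-oxopentyl)-1,3-dioxolane-2-carbaldehyde
Product: 17 7-methyl-1,4-dioxaspiro[4.5]dec-6-en-8-one, via β-hydroxy ketone 16 (not isolated)
Conditions: KOH (0.3 equiv), MeOH, 0.05 M, 0 °C → rt
Reagents that add atoms: none
Why: Intramolecular aldol condensation: only the ethyl-side enolate reaches the aldehyde through a six-membered (6-enolexo) transition state, the aldehyde has no α-hydrogen, and E1cB loss of water gives the conjugated enone, so the ring closure has a single regiochemical outcome.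

Step 12
Reactants: 17 7-methyl-1,4-dioxaspiro[4.5]dec-6-en-8-one; 18 (S)-1-amino-2-(methoxymethyl)pyrrolidine (SAMP)
Product: 19 (2S)-2-(methoxymethyl)-N-(7-methyl-1,4-dioxaspiro[4.5]dec-6-en-8-ylidene)pyrrolidin-1-amine
Conditions: 18 (1.2 equiv), TsOH·H2O (cat.), cyclohexane, reflux, Dean–Stark
Reagents that add atoms: none
Why: Condensation of ketone and hydrazine under water removal gives the Enders SAMP hydrazone; conjugate addition is disfavoured by the neighbouring quaternary ketal carbon.

**Fragment union and endgame**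

Step 13
Reactants: 19 (2S)-2-(methoxymethyl)-N-(7-methyl-1,4-dioxaspiro[4.5]dec-6-en-8-ylidene)pyrrolidin-1-amine; 8 (2E,6E,10E)-geranylgeranyl bromide
Product: 20 (2S)-2-(methoxymethyl)-N-[(9R)-7-methyl-9-[(2E,6E,10E)-3,7,11,15-tetramethylhexadeca-2,6,10,14-tetraen-1-yl]-1,4-dioxaspiro[4.5]dec-6-en-8-ylidene]pyrrolidin-1-amine
Conditions: LDA, THF, 0 °C, 4 h; then 8, −100 °C → rt
Reagents that add atoms: none
Why: Enders SAMP-hydrazone alkylation: only C9 carries acidic hydrogens, and the bromide attacks the methoxy-chelated lithium azaenolate by SN2 from the face left open by the pyrrolidine arm, which sets C9 as R.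

Step 14
Reactants: 20 the alkylated SAMP hydrazone
Product: 21 (9R)-7-methyl-9-[(2E,6E,10E)-3,7,11,15-tetramethylhexadeca-2,6,10,14-tetraen-1-yl]-1,4-dioxaspiro[4.5]dec-6-en-8-one
Conditions: sat. aq. oxalic acid, Et2O, rt (two-phase)
Reagents that add atoms: water, O
Why: Mild two-phase hydrazone hydrolysis returns the ketone without epimerising the α-centre, and the ketal survives because the conjugated carbonyl disfavours its ionisation.

Step 15
Reactants: 21 the (9R)-ketone
Product: 22 (8R,9R)-7-methyl-9-[(2E,6E,10E)-3,7,11,15-tetramethylhexadeca-2,6,10,14-tetraen-1-yl]-1,4-dioxaspiro[4.5]dec-6-en-8-ol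
Conditions: (S)-2-methyl-CBS-oxazaborolidine (C18H20BNO, 0.3 equiv), catecholborane, toluene, −78 °C; MeOH, then aq. NaOH
Reagents that add atoms: none
Why: Corey–Bakshi–Shibata reduction: the (S)-catalyst binds the ketone with the 7-methylalkenyl arm as the large group and delivers hydride 1,2 to give the 8R carbinol, cis to the C9 chain; catecholborane at −78 °C does not hydroborate the trisubstituted alkenes.

Step 16
Reactants: 22 the (8R,9R)-alcohol
Product: 23 (4R,5R)-4-hydroxy-3-methyl-5-[(2E,6E,10E)-3,7,11,15-tetramethylhexadeca-2,6,10,14-tetraen-1-yl]cyclohex-2-en-1-one (target)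
Conditions: 0.5 M aq. HCl, THF, 0 °C → rt
Reagents that add atoms: water, O
Why: Acid-catalysed ketal hydrolysis through a conjugated oxocarbenium ion unveils the enone; C8 and C9 of the spiro compound become C4 and C5 of the target with both centres untouched.

**Compound list**
1 | (2E,6E)-farnesol | CC(C)=CCC/C(C)=C/CC/C(C)=C/CO | starting material
2 | (2E,6E)-farnesyl bromide | CC(C)=CCC/C(C)=C/CC/C(C)=C/CBr | intermediate
3 | ethyl acetoacetate | CCOC(=O)CC(C)=O | starting material
4 | ethyl (6E,10E)-7,11,15-trimethyl-3-oxohexadeca-6,10,14-trienoate | CC(C)=CCC/C(C)=C/CC/C(C)=C/CCC(=O)CC(=O)OCC | intermediate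
5 | ethyl (2Z,6E,10E)-3-[(diethoxyphosphoryl)oxy]-7,11,15-trimethylhexadeca-2,6,10,14-tetraenoate | CC(C)=CCC/C(C)=C/CC/C(C)=C/CC/C(OP(=O)(OCC)OCC)=C/C(=O)OCC | intermediate
6 | ethyl (2E,6E,10E)-3,7,11,15-tetramethylhexadeca-2,6,10,14-tetraenoate | CC(C)=CCC/C(C)=C/CC/C(C)=C/CC/C(C)=C/C(=O)OCC | intermediate
7 | (2E,6E,10E)-geranylgeraniol | CC(C)=CCC/C(C)=C/CC/C(C)=C/CC/C(C)=C/CO | intermediate
8 | (2E,6E,10E)-geranylgeranyl bromide | CC(C)=CCC/C(C)=C/CC/C(C)=C/CC/C(C)=C/CBr | intermediate
9 | cyclopentane-1,3-dione | O=C1CCC(=O)C1 | starting material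
10 | 3-ethoxycyclopent-2-en-1-one | CCOC1=CC(=O)CC1 | intermediate
11 | 3-ethoxy-1-ethylcyclopent-2-en-1-ol (racemic) | CCOC1=CC(O)(CC)CC1 | intermediate (not isolated)
12 | 3-ethylcyclopent-2-en-1-one | CCC1=CC(=O)CC1 | intermediate
13 | 7-ethyl-1,4-dioxaspiro[4.4]non-6-ene | CCC1=CC2(CC1)OCCO2 | intermediate
14 | secondary ozonide (1,2,4-trioxolane) of 13 | CCC12CCC3(OCCO3)C(O1)OO2 | intermediate (not isolated)
15 | 2-(3-oxopentyl)-1,3-dioxolane-2-carbaldehyde | CCC(=O)CCC1(C=O)OCCO1 | intermediate
16 | 6-hydroxy-7-methyl-1,4-dioxaspiro[4.5]decan-8-one (diastereomer mixture) | CC1C(O)C2(CCC1=O)OCCO2 | intermediate (not isolated)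
17 | 7-methyl-1,4-dioxaspiro[4.5]dec-6-en-8-one | CC1=CC2(CCC1=O)OCCO2 | intermediate
18 | (S)-1-amino-2-(methoxymethyl)pyrrolidine (SAMP) | COC[C@@H]1CCCN1N | starting material
19 | (2S)-2-(methoxymethyl)-N-(7-methyl-1,4-dioxaspiro[4.5]dec-6-en-8-ylidene)pyrrolidin-1-amine (C=N geometry not fixed) | COC[C@@H]1CCCN1N=C1CCC2(OCCO2)C=C1C | intermediate
20 | (2S)-2-(methoxymethyl)-N-[(9R)-7-methyl-9-[(2E,6E,10E)-3,7,11,15-tetramethylhexadeca-2,6,10,14-tetraen-1-yl]-1,4-dioxaspiro[4.5]dec-6-en-8-ylidene]pyrrolidin-1-amine (C=N geometry not fixed) | CC(C)=CCC/C(C)=C/CC/C(C)=C/CC/C(C)=C/C[C@@H]1CC2(OCCO2)C=C(C)C1=NN1CCC[C@H]1COC | intermediate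
21 | (9R)-7-methyl-9-[(2E,6E,10E)-3,7,11,15-tetramethylhexadeca-2,6,10,14-tetraen-1-yl]-1,4-dioxaspiro[4.5]dec-6-en-8-one | CC(C)=CCC/C(C)=C/CC/C(C)=C/CC/C(C)=C/C[C@@H]1CC2(OCCO2)C=C(C)C1=O | intermediate
22 | (8R,9R)-7-methyl-9-[(2E,6E,10E)-3,7,11,15-tetramethylhexadeca-2,6,10,14-tetraen-1-yl]-1,4-dioxaspiro[4.5]dec-6-en-8-ol | CC(C)=CCC/C(C)=C/CC/C(C)=C/CC/C(C)=C/C[C@@H]1CC2(OCCO2)C=C(C)[C@@H]1O | intermediate
23 | (4R,5R)-4-hydroxy-3-methyl-5-[(2E,6E,10E)-3,7,11,15-tetramethylhexadeca-2,6,10,14-tetraen-1-yl]cyclohex-2-en-1-one | CC(C)=CCC/C(C)=C/CC/C(C)=C/CC/C(C)=C/C[C@@H]1CC(=O)C=C(C)[C@@H]1O | target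

**Step count**
Total: 16 steps. Longest linear sequence: 10 steps (steps 1–6 then 13–16; the ring-fragment line, steps 7–12 then 13–16, is equally long).

**Three steps most likely to fail**

Step 9 (ketalisation of the enone). The double bond may migrate out of conjugation, and ozonolysis of the migrated ketal would give the wrong keto-aldehyde. The fallback sets out from 12 and installs the alkene only after the ketal is in place. Reductive enolate formation (Li, liquid NH3, THF, −78 °C) and trapping with PhSeBr gives trans-3-ethyl-2-(phenylselanyl)cyclopentan-1-one F1. Ordinary ketalisation (ethylene glycol, TsOH·H2O, toluene, Dean–Stark), now with no alkene to migrate, gives trans-7-ethyl-6-(phenylselanyl)-1,4-dioxaspiro[4.4]nonane F2. Oxidation with H2O2 and pyridine in CH2Cl2 at 0 °C triggers selenoxide syn-elimination; the only β-hydrogen is at C7, so the alkene can form only in the 6,7-position. The route is rejoined at 13.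

Step 13 (auxiliary-controlled alkylation). Metalation of the conjugated hydrazone may be sluggish or the facial selectivity low. The fallback sets out from 17 and 8 and drops the auxiliary. The lithium enolate of 17 (LDA, THF/DMPU, −78 °C) is alkylated with 8 to give racemic 7-methyl-9-[(2E,6E,10E)-3,7,11,15-tetramethylhexadeca-2,6,10,14-tetraen-1-yl]-1,4-dioxaspiro[4.5]dec-6-en-8-one F3. The catalyst-controlled reduction of step 15 then gives the 8R carbinol from both enantiomers: 22 from the 9R ketone and the trans diastereomer (8R,9S)-7-methyl-9-[(2E,6E,10E)-3,7,11,15-tetramethylhexadeca-2,6,10,14-tetraen-1-yl]-1,4-dioxaspiro[4.5]dec-6-en-8-ol F4 from the 9S ketone. The two are separated by chromatography (at most half of the material is used), and the route is rejoined at 22.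

Step 15 (cis-selective reduction). The ring itself favours axial hydride attack and hence the trans alcohol, so catalyst control may be incomplete. The fallback sets out from 21 and uses inversion. Luche reduction (NaBH4, CeCl3·7H2O, MeOH, −78 °C) gives the trans alcohol (8S,9R)-7-methyl-9-[(2E,6E,10E)-3,7,11,15-tetramethylhexadeca-2,6,10,14-tetraen-1-yl]-1,4-dioxaspiro[4.5]dec-6-en-8-ol F5. Mitsunobu inversion (4-nitrobenzoic acid, PPh3, DIAD, THF, 0 °C) gives (8R,9R)-7-methyl-9-[(2E,6E,10E)-3,7,11,15-tetramethylhexadeca-2,6,10,14-tetraen-1-yl]-1,4-dioxaspiro[4.5]dec-6-en-8-yl 4-nitrobenzoate F6. Methanolysis (K2CO3, MeOH, rt) rejoins the route at 22.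

**Further compounds**
F1 | step 9 | trans-3-ethyl-2-(phenylselanyl)cyclopentan-1-one (racemic) | CC[C@@H]1CCC(=O)[C@H]1[Se]c1ccccc1
F2 | step 9 | trans-7-ethyl-6-(phenylselanyl)-1,4-dioxaspiro[4.4]nonane (racemic) | CC[C@@H]1CCC2(OCCO2)[C@H]1[Se]c1ccccc1
F3 | step 13 | racemic 7-methyl-9-[(2E,6E,10E)-3,7,11,15-tetramethylhexadeca-2,6,10,14-tetraen-1-yl]-1,4-dioxaspiro[4.5]dec-6-en-8-one | CC(C)=CCC/C(C)=C/CC/C(C)=C/CC/C(C)=C/CC1CC2(OCCO2)C=C(C)C1=O
F4 | step 13 | (8R,9S)-7-methyl-9-[(2E,6E,10E)-3,7,11,15-tetramethylhexadeca-2,6,10,14-tetraen-1-yl]-1,4-dioxaspiro[4.5]dec-6-en-8-ol | CC(C)=CCC/C(C)=C/CC/C(C)=C/CC/C(C)=C/C[C@H]1CC2(OCCO2)C=C(C)[C@@H]1O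
F5 | step 15 | (8S,9R)-7-methyl-9-[(2E,6E,10E)-3,7,11,15-tetramethylhexadeca-2,6,10,14-tetraen-1-yl]-1,4-dioxaspiro[4.5]dec-6-en-8-ol | CC(C)=CCC/C(C)=C/CC/C(C)=C/CC/C(C)=C/C[C@@H]1CC2(OCCO2)C=C(C)[C@H]1O
F6 | step 15 | (8R,9R)-7-methyl-9-[(2E,6E,10E)-3,7,11,15-tetramethylhexadeca-2,6,10,14-tetraen-1-yl]-1,4-dioxaspiro[4.5]dec-6-en-8-yl 4-nitrobenzoate | CC(C)=CCC/C(C)=C/CC/C(C)=C/CC/C(C)=C/C[C@@H]1CC2(OCCO2)C=C(C)[C@@H]1OC(=O)c1ccc(cc1)[N+](=O)[O-]
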